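Substrate left over is the end state to reckon first in these flasks. Each route to product spends one partner per substrate, and partner comes from the solid reagent, of which 0.0140 M is charged against 0.020 M of substrate.

    solid reagent ⇌ partner, rate k1*(cs1 - [partner]) while solid is left; crystals form when [partner] > cs1 (cs1 = 7.8 mM, k1 = 3.9 × 10⁻⁴ /s)
    substrate + partner + by-product → product + 2 by-product (k2 = 8.5 /M²/s)
    substrate + partner → product + by-product (k3 = 2.2 × 10⁻⁵ /M/s)

| setting | noon | midnight | dusk |
|---|---|---|---|
| substrate | 0.020 M | 0.020 M | 0.020 M |
| solid reagent | 0.0140 M | 0.0140 M | 0.0140 M |
| time | 2.5 h | 4.0 h | 6.0 h |

1. which of these there is most of at the end, counted by the substrate in it, noon (substrate / product)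
2. which of these there is most of at the end, counted by the substrate in it, midnight (substrate / product)
3. which of these there is most of at the end, counted by the substrate in it, dusk (substrate / product)
4. final amount of the leader among these, as a percentage of the substrate charged, in noon
5. final amount of the leader among these, as a percentage of the substrate charged, in midnight
6. final amount of the leader among these, as a percentage of the substrate charged, in dusk

My own reckoning takes one minus c(solid reagent)/c(substrate), which gives 30.0%. This is the substrate floor, the part of the charged substrate that finds no partner, with the solid reagent as limiting reagent. Product therefore stops at 70.0% of the substrate charged. The floor tells where a flask ends and not when it gets there, so my reckoning gives that ceiling and no leader for noon, midnight or dusk.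

The forecast goes further and names a leader for each flask: substrate at 71% in noon, product at 69% in midnight and product at 70% in dusk. It holds that “product is capped by the 0.014 M charge at 70%”.

The flask gives substrate at 74.6% in noon, product at 68.6% in midnight and product at 70.0% in dusk, so the forecast stands on each mark.

In noon, the half-life of partner by the by-product-assisted step falls from 9.7 d at 0.647 h to 0.30 h at 2.50 h, and substrate goes from 99.7% at 1.25 h to 74.6% at the end. Noon ends above the floor, while dusk ends with 30% of its substrate, level with the floor.

A neighbour like noon but with 0.012 M of substrate holds 1.17 equiv of solid reagent, so its floor is 0%. After 2.50 h that neighbour still has 96.5% of its substrate, with 3.54% as product.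

Its constants belong to no real substance; the run is a simulation.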